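**Strategy**

Ring A is built around its alkylated carbon instead of being alkylated afterwards: C3′, which bears the lavandulyl CH2, lies between the oxygenated carbons C2′ and C4′, and this is the pattern that results when a vinylketene combines with a silyl ynol ether. Heating 3-methoxycyclobut-2-enone with the triisopropylsilyl ynol ether of an open-chain (R)-enyne forms C3′–C4′ and C1′–C2′, closes the six-membered ring A and delivers the resorcinol monosilyl ether with the 6′-OMe in place, all in one operation. The precursor carries the C2″ stereocentre, taken from (S)-carvone, with isopropenyl, 3-methylbut-2-enyl and propargyl arms. The cinnamoyl unit is attached last by ortho-lithiation.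

Key step: step 8

Remark: the stereocentre is never touched; its descriptor changes from S (compounds 1, 2) to R (from compound 4 on) only through CIP ranking, and the 3-methylbut-2-enyl end is made by cross-metathesis so that no positional alkene isomers can arise.

**Route**

Step 1
Reactants: 1 (S)-(+)-carvone [(5S)-2-methyl-5-(prop-1-en-2-yl)cyclohex-2-en-1-one]
Product: 2 (1S,4S,6S)-1-methyl-4-(prop-1-en-2-yl)-7-oxabicyclo[4.1.0]heptan-2-one
Conditions: 30% aq H2O2, NaOH (0.3 equiv), MeOH, 0 °C
Reagents that add atoms: hydrogen peroxide, OO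
Why: Weitz–Scheffer nucleophilic epoxidation, in which hydroperoxide adds only to the electron-poor enone alkene (the isopropenyl group is inert) from the face opposite the isopropenyl substituent, which sets the two epoxide centres that are erased again in step 2.

Step 2
Reactants: 2 (1S,4S,6S)-1-methyl-4-(prop-1-en-2-yl)-7-oxabicyclo[4.1.0]heptan-2-one
Product: 4 (3R)-3-(prop-1-en-2-yl)hept-5-ynal, via epoxy tosylhydrazone 3 (not isolated)
Conditions: TsNHNH2 (1.0 equiv), CH2Cl2/AcOH (2:1), −20 °C → rt
Reagents that add atoms: none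
Why: Eschenmoser–Tanabe fragmentation, in which the hydrazone opens the epoxide and the resulting alkoxy diazene fragments with loss of N2 and sulfinate, turning the epoxide CH into the aldehyde and the former carbonyl carbon and its methyl-bearing neighbour into the methyl-capped alkyne without touching the isopropenyl-bearing centre.

Step 3
Reactants: 4 (3R)-3-(prop-1-en-2-yl)hept-5-ynal
Product: 5 (3R,5Z)-3-(prop-1-en-2-yl)hept-5-enal
Conditions: H2 (1 atm), Pd/CaCO3 poisoned with Pb(OAc)2, quinoline, EtOAc, rt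
Reagents that add atoms: none
Why: Lindlar semihydrogenation adds H2 syn on the poisoned palladium surface and stops at the cis-alkene, leaving the aldehyde and the 1,1-disubstituted alkene untouched.

Step 4
Reactants: 5 (3R,5Z)-3-(prop-1-en-2-yl)hept-5-enal
Product: 6 (3R)-6-methyl-3-(prop-1-en-2-yl)hept-5-enal
Conditions: 2-methylbut-2-ene (30 equiv), second-generation Grubbs catalyst RuCl2(=CHPh)(PCy3)(1,3-dimesitylimidazolidin-2-ylidene) (5 mol%), CH2Cl2, 40 °C, sealed tube
Reagents that add atoms: 2-methylbut-2-ene, CC=C(C)C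
Why: Olefin cross-metathesis exchanges the ethylidene end of the 1,2-disubstituted alkene for isopropylidene under the pressure of excess partner, while the gem-disubstituted isopropenyl group does not engage the ruthenium carbene, so the 3-methylbut-2-enyl terminus forms at a fixed position.

Step 5
Reactants: 6 (3R)-6-methyl-3-(prop-1-en-2-yl)hept-5-enal
Product: 8 (4R)-7-methyl-4-(prop-1-en-2-yl)oct-6-en-1-yne, via diazoalkene 7 (not isolated)
Conditions: dimethyl (1-diazo-2-oxopropyl)phosphonate (1.3 equiv), K2CO3 (2 equiv), MeOH, 0 °C → rt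
Reagents that add atoms: dimethyl (1-diazo-2-oxopropyl)phosphonate, CC(=O)C(=[N+]=[N-])P(=O)(OC)OC
Why: Ohira–Bestmann variant of the Seyferth–Gilbert homologation, in which the diazomethylphosphonate anion released by methanolysis olefinates the aldehyde to a diazoalkene that loses N2 and rearranges by 1,2-hydrogen shift to the terminal alkyne under conditions too mild to affect the β-stereocentre.

Step 6
Reactants: 8 (4R)-7-methyl-4-(prop-1-en-2-yl)oct-6-en-1-yne
Product: 11 triisopropyl{[(4R)-7-methyl-4-(prop-1-en-2-yl)oct-6-en-1-yn-1-yl]oxy}silane, via lithium acetylide 9 (not isolated), via lithium ynolate 10 (not isolated)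
Conditions: n-BuLi (1.05 equiv), THF, −78 °C; then LiOOt-Bu [from t-BuOOH and LiN(SiMe3)2, THF, −78 °C], −78 → 0 °C; then i-Pr3SiOTf (1.2 equiv), −78 → 0 °C
Reagents that add atoms: tert-butyl hydroperoxide, CC(C)(C)OO; triisopropylsilyl trifluoromethanesulfonate, CC(C)[Si](C(C)C)(C(C)C)OS(=O)(=O)C(F)(F)F
Why: Acetylide oxidation by lithium tert-butyl peroxide (oxygen transfer with loss of tert-butoxide) gives the lithium ynolate, which the bulky silyl triflate traps on oxygen to the chromatographically stable silyl ynol ether, the isolated alkenes being inert to the nucleophilic peroxide.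

Step 7
Reactants: 12 3-ethoxycyclobut-2-en-1-one
Product: 14 3-methoxycyclobut-2-en-1-one, via mixed ketal 13 (not isolated)
Conditions: MeOH (solvent, large excess), camphorsulfonic acid (2 mol%), 0 °C → rt; NaHCO3; evaporate and repeat once; bulb-to-bulb distillation
Reagents that add atoms: methanol, CO
Why: Acid-catalysed transetherification of a vinylogous ester, in which methanol adds at C3 to give the mixed 3,3-dialkoxycyclobutanone that loses ethanol, the large excess of methanol carrying the exchange to completion.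

Step 8
Reactants: 11 triisopropyl{[(4R)-7-methyl-4-(prop-1-en-2-yl)oct-6-en-1-yn-1-yl]oxy}silane; 14 3-methoxycyclobut-2-en-1-one
Product: 19 5-methoxy-2-[(2R)-5-methyl-2-(prop-1-en-2-yl)hex-4-en-1-yl]-3-[(triisopropylsilyl)oxy]phenol, via vinylketene 15 (not isolated), via vinylcyclobutenone 16 (not isolated), via dienylketene 17 (not isolated), via cyclohexadienone 18 (not isolated)
Conditions: 14 (1.3 equiv), toluene (0.4 M), 80 °C, 12 h, then 100 °C, 2 h, argon, sealed tube
Reagents that add atoms: none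
Why: Thermal four-electron electrocyclic opening of 14 gives vinylketene 15, whose carbonyl carbon is attacked by the alkyl-bearing carbon of ynol ether 11 in a [2+2] cycloaddition to vinylcyclobutenone 16, and a second four-electron opening gives dienylketene 17, which closes to 18 and enolises to the phenol. The closest known reaction type is the Danheiser benzannulation of cyclobutenones with trialkylsilyloxyalkynes, which gives resorcinol monosilyl ethers. Ring A, the only ring formed, is closed by a thermal six-electron disrotatory electrocyclisation that joins the ketene carbon (future C4′) to the terminal CH2 of the methoxydiene (future C5′), the two new skeletal bonds C3′–C4′ and C1′–C2′ having been made in the [2+2] step. No stereocentre is created, and the existing C2″ centre is remote from all reacting atoms and not enolisable, so its configuration is carried through unchanged. The selectivity required is the orientation of the [2+2] step, which must place the lavandulyl CH2 on the carbon between the two oxygenated carbons, and it is secured by the polarisation of the ynol ether, nucleophilic at the carbon remote from oxygen, toward the electrophilic ketene carbon. The neutral thermal conditions spare the acid-sensitive 1,5-diene, and the unactivated alkenes do not compete with the electron-rich alkyne for the ketene.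

Step 9
Reactants: 19 5-methoxy-2-[(2R)-5-methyl-2-(prop-1-en-2-yl)hex-4-en-1-yl]-3-[(triisopropylsilyl)oxy]phenol
Product: 20 5-methoxy-2-[(2R)-5-methyl-2-(prop-1-en-2-yl)hex-4-en-1-yl]benzene-1,3-diol
Conditions: Bu4NF (1.2 equiv), AcOH (1.2 equiv), THF, 0 °C
Reagents that add atoms: none
Why: Fluoride-induced cleavage of the aryl silyl ether under acetic acid buffering frees the second phenol and gives a resorcinol whose two ring CH positions are equivalent, so the later acylation has no site problem.

Step 10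
Reactants: 20 5-methoxy-2-[(2R)-5-methyl-2-(prop-1-en-2-yl)hex-4-en-1-yl]benzene-1,3-diol
Product: 21 5-methoxy-1,3-bis(methoxymethoxy)-2-[(2R)-5-methyl-2-(prop-1-en-2-yl)hex-4-en-1-yl]benzene
Conditions: MeOCH2Cl (3 equiv), i-Pr2NEt (4 equiv), CH2Cl2, 0 → 40 °C
Reagents that add atoms: chloromethyl methyl ether, COCCl
Why: Methoxymethyl protection by O-alkylation of both phenols with the reactive α-chloro ether under amine base installs the ortho-directing groups needed in step 13 without acid that could cyclise a phenol onto the diene.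

Step 11
Reactants: 22 2,4-dihydroxybenzaldehyde
Product: 23 2,4-bis(methoxymethoxy)benzaldehyde
Conditions: MeOCH2Cl (3 equiv), i-Pr2NEt (4 equiv), CH2Cl2, 0 → 40 °C
Reagents that add atoms: chloromethyl methyl ether, COCCl
Why: Methoxymethyl protection by O-alkylation of both phenols, the hydrogen-bonded 2-OH being covered by the excess reagent and gentle heating.

Step 12
Reactants: 23 2,4-bis(methoxymethoxy)benzaldehyde
Product: 24 (2E)-3-[2,4-bis(methoxymethoxy)phenyl]-N-methoxy-N-methylprop-2-enamide
Conditions: (EtO)2P(O)CH2C(O)N(OMe)Me (1.2 equiv), NaH (1.2 equiv), THF, 0 °C → rt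
Reagents that add atoms: diethyl {2-[methoxy(methyl)amino]-2-oxoethyl}phosphonate, CCOP(=O)(CC(=O)N(C)OC)OCC
Why: Horner–Wadsworth–Emmons olefination with the stabilised amide phosphonate carbanion gives the (E)-enamide through the thermodynamically controlled elimination pathway.

Step 13
Reactants: 21 5-methoxy-1,3-bis(methoxymethoxy)-2-[(2R)-5-methyl-2-(prop-1-en-2-yl)hex-4-en-1-yl]benzene; 24 (2E)-3-[2,4-bis(methoxymethoxy)phenyl]-N-methoxy-N-methylprop-2-enamide
Product: 27 (2E)-3-[2,4-bis(methoxymethoxy)phenyl]-1-{6-methoxy-2,4-bis(methoxymethoxy)-3-[(2R)-5-methyl-2-(prop-1-en-2-yl)hex-4-en-1-yl]phenyl}prop-2-en-1-one, via aryllithium 25 (not isolated), via lithium hemiaminal 26 (not isolated)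
Conditions: n-BuLi (1.1 equiv), THF, 0 °C, 1 h; then 24 (1.2 equiv), −78 → 0 °C; H2O quench
Reagents that add atoms: none
Why: Directed ortho-metalation at the ring CH flanked by OCH2OMe and OMe is followed by Weinreb ketone synthesis, in which the aryllithium adds to the amide carbonyl and the chelated tetrahedral adduct persists until the quench, so the enone is released only after the organolithium is gone.

Step 14
Reactants: 27 (2E)-3-[2,4-bis(methoxymethoxy)phenyl]-1-{6-methoxy-2,4-bis(methoxymethoxy)-3-[(2R)-5-methyl-2-(prop-1-en-2-yl)hex-4-en-1-yl]phenyl}prop-2-en-1-one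
Product: 28 kuraridin [(2E)-1-{2,4-dihydroxy-6-methoxy-3-[(2R)-5-methyl-2-(prop-1-en-2-yl)hex-4-en-1-yl]phenyl}-3-(2,4-dihydroxyphenyl)prop-2-en-1-one]
Conditions: 3 M aq HCl (10 equiv), MeOH, rt → 40 °C, dark, argon
Reagents that add atoms: none
Why: Acid-catalysed acetal solvolysis of the four methoxymethyl ethers in methanol, a standard release of prenylated 2′-hydroxychalcones, should free the phenols under dilute, cool and light-excluded conditions that leave the alkenes, the E-enone and the stereocentre untouched.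

**Compound list**

1 | (S)-(+)-carvone, (5S)-2-methyl-5-(prop-1-en-2-yl)cyclohex-2-en-1-one | CC1=CC[C@@H](CC1=O)C(C)=C | starting material
2 | (1S,4S,6S)-1-methyl-4-(prop-1-en-2-yl)-7-oxabicyclo[4.1.0]heptan-2-one | C[C@]12O[C@H]1C[C@@H](CC2=O)C(C)=C | intermediate
3 | 4-methylbenzenesulfonylhydrazone of epoxy ketone 2 (ring stereocentres as in 2) | C[C@]12O[C@H]1C[C@@H](CC2=NNS(=O)(=O)c3ccc(C)cc3)C(C)=C | intermediate (not isolated)
4 | (3R)-3-(prop-1-en-2-yl)hept-5-ynal | O=CC[C@@H](CC#CC)C(C)=C | intermediate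
5 | (3R,5Z)-3-(prop-1-en-2-yl)hept-5-enal | O=CC[C@@H](C/C=C\C)C(C)=C | intermediate
6 | (3R)-6-methyl-3-(prop-1-en-2-yl)hept-5-enal | O=CC[C@@H](CC=C(C)C)C(C)=C | intermediate
7 | (4R)-1-diazo-7-methyl-4-(prop-1-en-2-yl)octa-1,6-diene | [N-]=[N+]=C=CC[C@@H](CC=C(C)C)C(C)=C | intermediate (not isolated)
8 | (4R)-7-methyl-4-(prop-1-en-2-yl)oct-6-en-1-yne | C#CC[C@@H](CC=C(C)C)C(C)=C | intermediate
9 | [(4R)-7-methyl-4-(prop-1-en-2-yl)oct-6-en-1-yn-1-yl]lithium | [Li]C#CC[C@@H](CC=C(C)C)C(C)=C | intermediate (not isolated)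
10 | lithium (4R)-7-methyl-4-(prop-1-en-2-yl)oct-6-en-1-yn-1-olate | [Li]OC#CC[C@@H](CC=C(C)C)C(C)=C | intermediate (not isolated)
11 | triisopropyl{[(4R)-7-methyl-4-(prop-1-en-2-yl)oct-6-en-1-yn-1-yl]oxy}silane | C=C(C)[C@H](CC=C(C)C)CC#CO[Si](C(C)C)(C(C)C)C(C)C | intermediate
12 | 3-ethoxycyclobut-2-en-1-one | CCOC1=CC(=O)C1 | starting material
13 | 3-ethoxy-3-methoxycyclobutan-1-one | CCOC1(OC)CC(=O)C1 | intermediate (not isolated)
14 | 3-methoxycyclobut-2-en-1-one | COC1=CC(=O)C1 | intermediate
15 | 3-methoxybuta-1,3-dien-1-one | COC(=C)C=C=O | intermediate (not isolated)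
16 | 4-(1-methoxyethenyl)-2-[(2R)-5-methyl-2-(prop-1-en-2-yl)hex-4-en-1-yl]-3-[(triisopropylsilyl)oxy]cyclobut-2-en-1-one (both configurations at ring C4) | C=C(C)[C@H](CC=C(C)C)CC1=C(O[Si](C(C)C)(C(C)C)C(C)C)C(C(=C)OC)C1=O | intermediate (not isolated)
17 | (3E)-5-methoxy-2-[(2R)-5-methyl-2-(prop-1-en-2-yl)hex-4-en-1-yl]-3-[(triisopropylsilyl)oxy]hexa-1,3,5-trien-1-one | C=C(C)[C@H](CC=C(C)C)CC(=C=O)/C(O[Si](C(C)C)(C(C)C)C(C)C)=C\C(OC)=C | intermediate (not isolated)
18 | 5-methoxy-2-[(2R)-5-methyl-2-(prop-1-en-2-yl)hex-4-en-1-yl]-3-[(triisopropylsilyl)oxy]cyclohexa-2,4-dien-1-one | C=C(C)[C@H](CC=C(C)C)CC1=C(O[Si](C(C)C)(C(C)C)C(C)C)C=C(OC)CC1=O | intermediate (not isolated)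
19 | 5-methoxy-2-[(2R)-5-methyl-2-(prop-1-en-2-yl)hex-4-en-1-yl]-3-[(triisopropylsilyl)oxy]phenol | C=C(C)[C@H](CC=C(C)C)Cc1c(O)cc(OC)cc1O[Si](C(C)C)(C(C)C)C(C)C | intermediate
20 | 5-methoxy-2-[(2R)-5-methyl-2-(prop-1-en-2-yl)hex-4-en-1-yl]benzene-1,3-diol | C=C(C)[C@H](CC=C(C)C)Cc1c(O)cc(OC)cc1O | intermediate
21 | 5-methoxy-1,3-bis(methoxymethoxy)-2-[(2R)-5-methyl-2-(prop-1-en-2-yl)hex-4-en-1-yl]benzene | C=C(C)[C@H](CC=C(C)C)Cc1c(OCOC)cc(OC)cc1OCOC | intermediate
22 | 2,4-dihydroxybenzaldehyde | O=Cc1ccc(O)cc1O | starting material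
23 | 2,4-bis(methoxymethoxy)benzaldehyde | O=Cc1ccc(OCOC)cc1OCOC | intermediate
24 | (2E)-3-[2,4-bis(methoxymethoxy)phenyl]-N-methoxy-N-methylprop-2-enamide | CON(C)C(=O)/C=C/c1ccc(OCOC)cc1OCOC | intermediate
25 | {6-methoxy-2,4-bis(methoxymethoxy)-3-[(2R)-5-methyl-2-(prop-1-en-2-yl)hex-4-en-1-yl]phenyl}lithium | [Li]c1c(OC)cc(OCOC)c(C[C@@H](CC=C(C)C)C(C)=C)c1OCOC | intermediate (not isolated)
26 | lithium alkoxide of the N-methoxy-N-methyl hemiaminal from 25 and 24 (both configurations at the new carbinol carbon) | [Li]OC(/C=C/c1ccc(OCOC)cc1OCOC)(N(C)OC)c1c(OC)cc(OCOC)c(C[C@@H](CC=C(C)C)C(C)=C)c1OCOC | intermediate (not isolated)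
27 | (2E)-3-[2,4-bis(methoxymethoxy)phenyl]-1-{6-methoxy-2,4-bis(methoxymethoxy)-3-[(2R)-5-methyl-2-(prop-1-en-2-yl)hex-4-en-1-yl]phenyl}prop-2-en-1-one | C=C(C)[C@H](CC=C(C)C)Cc1c(OCOC)cc(OC)c(C(=O)/C=C/c2ccc(OCOC)cc2OCOC)c1OCOC | intermediate
28 | kuraridin | C=C(C)[C@H](CC=C(C)C)Cc1c(O)cc(OC)c(C(=O)/C=C/c2ccc(O)cc2O)c1O | target

**Step count**

Total step count: 14. Longest linear sequence: 11 steps (steps 1–6, 8, 9, 10, 13, 14).

**Steps most likely to fail**

1. Step 8 (benzannulation). The donor-substituted cyclobutenone may open too slowly at temperatures the silyl ynol ether tolerates (thermal silyl shift to a silylketene), and the freed phenol may be acylated by excess ketene. The fallback sets out from 11 and returns at 19. Commercial methyl (2E)-3-methoxybut-2-enoate is saponified (LiOH, THF/H2O) to (2E)-3-methoxybut-2-enoic acid F1, which oxalyl chloride converts into (2E)-3-methoxybut-2-enoyl chloride F2. Slow addition of Et3N to F2 and 11 in CH2Cl2 at 0 °C generates vinylketene 15 by 1,4-dehydrochlorination at a temperature where capture by the ynol ether is the only open channel. Vinylcyclobutenone 16 is then isolated and, free of ketene precursors, warmed in toluene (80 °C) to open and close to 19. Both operations are known chemistry (vinylketenes from unsaturated acid chlorides with amine base; their cycloaddition to heteroatom-substituted alkynes), and this path does not depend on the supply of 14.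

2. Step 13 (acylation). The hindered aryllithium may add in conjugate fashion to the enamide, or act as a base toward it, instead of attacking the amide carbonyl. The fallback sets out from 21 and returns at 27. Aryllithium 25, generated as in step 13, is quenched with N-methoxy-N-methylacetamide to give 1-{6-methoxy-2,4-bis(methoxymethoxy)-3-[(2R)-5-methyl-2-(prop-1-en-2-yl)hex-4-en-1-yl]phenyl}ethan-1-one F3. Claisen–Schmidt condensation of F3 with aldehyde 23 (KOH, EtOH/H2O, rt) then builds the E-enone of 27 by aldol addition and dehydration, so that no conjugated acceptor is ever exposed to the organolithium.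

3. Step 14 (acidic release). During acetal cleavage the freed 2′-OH may close onto the enone (flavanone formation), a phenol may add to the protonated isopropenyl group (chroman formation), or the enone may isomerise toward a flavylium salt. The fallback avoids acid altogether; it sets out from 19 and 22 and returns at 28.
   - Ring A partner: 19 is silylated (i-Pr3SiOTf, 2,6-lutidine, CH2Cl2, 0 °C) to 5-methoxy-2-[(2R)-5-methyl-2-(prop-1-en-2-yl)hex-4-en-1-yl]-1,3-bis[(triisopropylsilyl)oxy]benzene F4. Bromination (N-bromosuccinimide, MeCN, −30 → 0 °C, dark) at one of the two equivalent ring CH positions gives 2-bromo-1-methoxy-4-[(2R)-5-methyl-2-(prop-1-en-2-yl)hex-4-en-1-yl]-3,5-bis[(triisopropylsilyl)oxy]benzene F5.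
   - Ring B partner: 22 is silylated (i-Pr3SiCl, imidazole, DMF) to 2,4-bis[(triisopropylsilyl)oxy]benzaldehyde F6 and olefinated as in step 12 to (2E)-3-{2,4-bis[(triisopropylsilyl)oxy]phenyl}-N-methoxy-N-methylprop-2-enamide F7.
   - Coupling and release: bromine–lithium exchange on F5 (t-BuLi, Et2O, −78 °C, kept cold to prevent silyl migration from oxygen to carbon) gives {6-methoxy-3-[(2R)-5-methyl-2-(prop-1-en-2-yl)hex-4-en-1-yl]-2,4-bis[(triisopropylsilyl)oxy]phenyl}lithium F8. Addition of F8 to F7 gives (2E)-3-{2,4-bis[(triisopropylsilyl)oxy]phenyl}-1-{6-methoxy-3-[(2R)-5-methyl-2-(prop-1-en-2-yl)hex-4-en-1-yl]-2,4-bis[(triisopropylsilyl)oxy]phenyl}prop-2-en-1-one F9. Buffered fluoride (Bu4NF, AcOH, THF, 0 °C) then removes all four silyl groups to give 28.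

Further compounds
F1 | step 8 | (2E)-3-methoxybut-2-enoic acid | CO/C(C)=C/C(=O)O
F2 | step 8 | (2E)-3-methoxybut-2-enoyl chloride | CO/C(C)=C/C(Cl)=O
F3 | step 13 | 1-{6-methoxy-2,4-bis(methoxymethoxy)-3-[(2R)-5-methyl-2-(prop-1-en-2-yl)hex-4-en-1-yl]phenyl}ethan-1-one | CC(=O)c1c(OC)cc(OCOC)c(C[C@@H](CC=C(C)C)C(C)=C)c1OCOC
F4 | step 14 | 5-methoxy-2-[(2R)-5-methyl-2-(prop-1-en-2-yl)hex-4-en-1-yl]-1,3-bis[(triisopropylsilyl)oxy]benzene | C=C(C)[C@H](CC=C(C)C)Cc1c(O[Si](C(C)C)(C(C)C)C(C)C)cc(OC)cc1O[Si](C(C)C)(C(C)C)C(C)C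
F5 | step 14 | 2-bromo-1-methoxy-4-[(2R)-5-methyl-2-(prop-1-en-2-yl)hex-4-en-1-yl]-3,5-bis[(triisopropylsilyl)oxy]benzene | C=C(C)[C@H](CC=C(C)C)Cc1c(O[Si](C(C)C)(C(C)C)C(C)C)cc(OC)c(Br)c1O[Si](C(C)C)(C(C)C)C(C)C
F6 | step 14 | 2,4-bis[(triisopropylsilyl)oxy]benzaldehyde | O=Cc1ccc(O[Si](C(C)C)(C(C)C)C(C)C)cc1O[Si](C(C)C)(C(C)C)C(C)C
F7 | step 14 | (2E)-3-{2,4-bis[(triisopropylsilyl)oxy]phenyl}-N-methoxy-N-methylprop-2-enamide | CON(C)C(=O)/C=C/c1ccc(O[Si](C(C)C)(C(C)C)C(C)C)cc1O[Si](C(C)C)(C(C)C)C(C)C
F8 | step 14 | {6-methoxy-3-[(2R)-5-methyl-2-(prop-1-en-2-yl)hex-4-en-1-yl]-2,4-bis[(triisopropylsilyl)oxy]phenyl}lithium | [Li]c1c(OC)cc(O[Si](C(C)C)(C(C)C)C(C)C)c(C[C@@H](CC=C(C)C)C(C)=C)c1O[Si](C(C)C)(C(C)C)C(C)C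
F9 | step 14 | (2E)-3-{2,4-bis[(triisopropylsilyl)oxy]phenyl}-1-{6-methoxy-3-[(2R)-5-methyl-2-(prop-1-en-2-yl)hex-4-en-1-yl]-2,4-bis[(triisopropylsilyl)oxy]phenyl}prop-2-en-1-one | C=C(C)[C@H](CC=C(C)C)Cc1c(O[Si](C(C)C)(C(C)C)C(C)C)cc(OC)c(C(=O)/C=C/c2ccc(O[Si](C(C)C)(C(C)C)C(C)C)cc2O[Si](C(C)C)(C(C)C)C(C)C)c1O[Si](C(C)C)(C(C)C)C(C)C
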